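**Strategy**

Everything rests on cutting the N1–C2 bond of the pyrrole ring. The feature exploited is the bromine on C2, the pyrrole carbon bonded to N1: read backwards, C3 and C2 are the two carbons of a gem-dibromovinyl group ortho to an aniline nitrogen, while the second ortho carbon of that benzene ring is C7 with its bromine in place from the start. In one metal-free operation, base strips HBr from the alkene and the nitrogen anion closes the five-membered ring onto the resulting bromoalkyne, so CBr4 supplies the C2 bromine and no regioselective C2 halogenation is needed. The precursor is the N-mesyl derivative of 2-bromo-6-(2,2-dibromoethenyl)aniline. C3 bromination and mesyl removal finish the synthesis.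

Key step: step 4

Remark on the chemistry: the target has no stereocentre. It is assumed to share the acid and light sensitivity of other N–H 2,3-dihaloindoles, so the N–H is released only in the last step and handled cold and in the dark.

**Route**

Step 1
Reactants: 1 3-bromo-2-nitrobenzaldehyde; 2 carbon tetrabromide
Product: 3 1-bromo-3-(2,2-dibromoethenyl)-2-nitrobenzene
Conditions: CBr4 (2 equiv), PPh3 (4 equiv), CH2Cl2, 0 °C to rt
Reagents that add atoms: carbon tetrabromide, BrC(Br)(Br)Br
Why: Ramirez dibromoolefination (the first stage of the Corey–Fuchs sequence): the ylide Ph3P=CBr2 generated from PPh3 and CBr4 should engage the electron-poor aldehyde in a Wittig reaction at 0 °C, a temperature at which PPh3 touches neither the nitro group nor the aryl bromide.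

Step 2
Reactants: 3 1-bromo-3-(2,2-dibromoethenyl)-2-nitrobenzene
Product: 4 2-bromo-6-(2,2-dibromoethenyl)aniline
Conditions: Fe powder (5 equiv), AcOH/EtOH, 70 °C
Reagents that add atoms: none
Why: Béchamp-type reduction with Fe in acid delivers electrons and protons to the nitro group only, so the amine should form while the aryl and vinylic C–Br bonds, which hydrogenation over Pd/C would endanger, stay intact.

Step 3
Reactants: 4 2-bromo-6-(2,2-dibromoethenyl)aniline; 5 methanesulfonyl chloride
Product: 6 N-[2-bromo-6-(2,2-dibromoethenyl)phenyl]methanesulfonamide
Conditions: MsCl (1.3 equiv), pyridine, 0 °C to 40 °C
Reagents that add atoms: methanesulfonyl chloride, CS(=O)(=O)Cl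
Why: N-sulfonylation of an aniline: pyridine is too weak a base to deprotonate the first-formed sulfonamide, so the reaction should stop after one mesyl group, which is chosen because it makes the N–H acidic enough for a carbonate base and is the smallest sulfonyl group that can later sit between the C2 and C7 bromines.

Step 4
Reactants: 6 N-[2-bromo-6-(2,2-dibromoethenyl)phenyl]methanesulfonamide
Product: 8 2,7-dibromo-1-(methylsulfonyl)-1H-indole, via bromoalkyne 7 (not isolated)
Conditions: Cs2CO3 (2.5 equiv), dry DMF (0.05 M), 70 °C, N2
Reagents that add atoms: none
Why: Cs2CO3 first deprotonates the acidic N–H and then takes the vinylic hydrogen, so that the geminal bromide anti to it leaves (E2) and bromoalkyne 7 is formed; the nitrogen anion adds to the bromine-bearing alkyne carbon to make N1–C2, and the in-plane C3 vinyl anion is protonated by CsHCO3. A direct addition–elimination of the nitrogen anion at the CBr2 carbon cannot be ruled out and would give the same product. The closest known reaction type is the transition-metal-free, carbonate-promoted cyclisation of ortho-(2,2-dibromovinyl)-N-sulfonylanilines to N-sulfonyl-2-bromoindoles. The pyrrole ring closes in the 5-endo-dig mode, the 4-exo-dig attack at the aryl-bearing alkyne carbon being out of geometric reach, and no stereocentre is created. The step must tell three C–Br bonds apart: only the geminal vinylic pair has a neighbouring hydrogen to eliminate with, the aryl C–Br bond (future C7) has no reaction channel without a transition metal, and the C2–Br bond of 8 lies on an aromatic ring that carbonate does not attack. High dilution and a moderate temperature should keep intermolecular addition of the anion to 7 behind the ring closure.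

Step 5
Reactants: 8 2,7-dibromo-1-(methylsulfonyl)-1H-indole; 9 bromine
Product: 10 2,3,7-tribromo-1-(methylsulfonyl)-1H-indole
Conditions: Br2 (1.2 equiv), CH2Cl2, 0 °C to rt, dark
Reagents that add atoms: bromine, BrBr
Why: Electrophilic aromatic substitution: C3 is the only free pyrrole carbon and the cation formed by attack there is stabilised by N1 and by the lone pairs of the C2 bromine, whereas the benzene ring is deactivated by the C7 bromine, and Br2 is preferred to NBS because N-sulfonylindoles need the stronger electrophile.

Step 6
Reactants: 10 2,3,7-tribromo-1-(methylsulfonyl)-1H-indole
Product: 11 2,3,7-tribromo-1H-indole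
Conditions: LiOH·H2O (3 equiv), THF/H2O, 0 °C to rt, dark
Reagents that add atoms: none
Why: Basic hydrolysis of an N-sulfonylindole (attack of hydroxide at sulfur or E1cB loss of sulfene): the tribromoindolide is a good leaving group and the mesyl group is squeezed between two bromines, so cleavage should run at or below room temperature, and hydroxide in place of methoxide turns the mesyl group into inert LiOSO2CH3 and not into methyl methanesulfonate, which could methylate N1.

**Compound list**

1 | 3-bromo-2-nitrobenzaldehyde | O=Cc1cccc(Br)c1[N+](=O)[O-] | starting material
2 | carbon tetrabromide | BrC(Br)(Br)Br | starting material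
3 | 1-bromo-3-(2,2-dibromoethenyl)-2-nitrobenzene | O=[N+]([O-])c1c(Br)cccc1C=C(Br)Br | intermediate
4 | 2-bromo-6-(2,2-dibromoethenyl)aniline | Nc1c(Br)cccc1C=C(Br)Br | intermediate
5 | methanesulfonyl chloride | CS(=O)(=O)Cl | starting material
6 | N-[2-bromo-6-(2,2-dibromoethenyl)phenyl]methanesulfonamide | CS(=O)(=O)Nc1c(Br)cccc1C=C(Br)Br | intermediate
7 | N-[2-bromo-6-(bromoethynyl)phenyl]methanesulfonamide | CS(=O)(=O)Nc1c(Br)cccc1C#CBr | intermediate
8 | 2,7-dibromo-1-(methylsulfonyl)-1H-indole | CS(=O)(=O)n1c(Br)cc2cccc(Br)c21 | intermediate
9 | bromine | BrBr | starting material
10 | 2,3,7-tribromo-1-(methylsulfonyl)-1H-indole | CS(=O)(=O)n1c(Br)c(Br)c2cccc(Br)c21 | intermediate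
11 | 2,3,7-tribromo-1H-indole | Brc1[nH]c2c(Br)cccc2c1Br | target

Total step count: 6
Longest linear sequence: 6 steps (fully linear from 1)

**Steps most likely to fail**

Step 4 (key step).
- **Risk:** ring closure may be slow, because the sulfonamide anion is weakly nucleophilic and the mesyl group is pushed against the ortho bromine as the ring forms. The bromoalkyne could then be consumed by intermolecular addition, by oligomerisation or by halophilic loss of its bromine. The strained mesyl group could also be shed early under the basic conditions. Material that has lost it can still be advanced by the reversed end-game given under step 5.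
- **Fallback:** it sets out from 6 and comes back at 8. The N1–C2 bond is made by an Ullmann–Goldberg-type intramolecular vinylic amidation instead of by elimination–addition. Conditions are CuBr (10 mol %), N,N'-dimethylethane-1,2-diamine (20 mol %), K2CO3 (2 equiv), toluene, 90 °C. Monovalent copper bound to the sulfonamide nitrogen couples with the vinylic C–Br bond cis to the ring. In the non-polar medium dehydrobromination is slow, so no free bromoalkyne is exposed. This type of copper-catalysed closure is known for gem-dibromovinyl anilides. The five-membered ring closure should outrun any intermolecular coupling at the aryl bromide. No compound outside the list is formed (F0).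

Step 5.
- **Risk:** substitution may be sluggish or incomplete, because the pyrrole ring is deactivated by the sulfonyl group and by two bromines. Forcing conditions could then bring attack on the benzene ring.
- **Fallback:** it sets out from 8 and comes back at target 11 by reversing the order of the end-game. The mesyl group is cleaved first (LiOH·H2O, THF/H2O, rt) to give 2,7-dibromo-1H-indole F1. Its free pyrrole ring is far more nucleophilic at C3. It should therefore take up one bromine with NBS (1.0 equiv) in THF at −78 °C to 0 °C in the dark, which gives 11 directly.

Step 3.
- **Risk:** the sulfonylation may stall at the hindered, electron-poor nitrogen flanked by two ortho substituents. When the reaction is pushed it may overshoot to double sulfonylation.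
- **Fallback:** it sets out from 4 and comes back at 6, and double sulfonylation is made the goal. MsCl (3 equiv) and Et3N in CH2Cl2 at 0 °C act through sulfene and should drive the aniline fully to N-[2-bromo-6-(2,2-dibromoethenyl)phenyl]-N-(methylsulfonyl)methanesulfonamide F2. One mesyl group is then removed with aqueous NaOH in THF at rt. The sulfonimide is an activated sulfonyl donor, and the sulfonamide anion it releases resists a second cleavage.

**Further compounds**

F0 | step 4 | none | none
F1 | step 5 | 2,7-dibromo-1H-indole | Brc1cc2cccc(Br)c2[nH]1
F2 | step 3 | N-[2-bromo-6-(2,2-dibromoethenyl)phenyl]-N-(methylsulfonyl)methanesulfonamide | CS(=O)(=O)N(c1c(Br)cccc1C=C(Br)Br)S(C)(=O)=O
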